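## Structural features

The target is a (2R,3R)-dihydroflavonol: a benzene ring A fused to a dihydropyranone ring C (O1, C2, C3, C4, C4a, C8a), with a 4-hydroxyphenyl ring B on C2, a hydroxyl on C3 and the ketone at C4. C2 and C3 are adjacent, both carry oxygen, and their substituents are trans. Ring A is a fully differentiated phloroglucinol: 5-OH chelated to the ketone, 7-OH, and between them at C6 a 2-methylbut-3-en-2-yl group bonded through its quaternary carbon; C8 is the only C–H of ring A. The β-aryloxy ketone with its acidic C3–H opens or epimerises in base, the free 4′-phenol can open the C2–O1 bond through a quinone methide, and the 3-hydroxy ketone is easily oxidised to the flavonol. The terminal alkene rules out hydrogenolysis and, in strong acid, is attacked by the flanking phenols. The real difficulty is twofold: the two oxygenated stereocentres must be set in the absolute sense without equilibrating conditions, and the two carbonyl-flanked oxygens of ring A must be told apart, because closing ring C on the wrong one gives the 8-substituted isomer. The key step uses the position of C3: it bears oxygen and lies between the C4 carbonyl and the C2 carbinol, so it can enter as the carbene carbon of a ring A diazomethyl ketone, taking its oxygen from an alcohol and its bond to C2 from the aldehyde that brings ring B.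

## Logic of the disconnections

Target numbering is used for all atoms, also in open-chain compounds.

16 ⇐ 14 (through 15). The O5–Si, O7–Si and O4′–acyl bonds are cut. The phenols stay masked to the end because the free polyphenol is sensitive to base and oxidants. The gain is a last operation that is only deprotection; the demand is near-neutral conditions that touch neither C2 nor C3.

14 ⇐ 13. The O3–CH2 bond of the 4-methoxybenzyl ether is cut. It is removed oxidatively while every phenol is still masked. The demand is an oxidant that attacks only the electron-rich benzyl ether and leaves C2–H and the alkene alone.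

13 ⇐ 12. The O1–C2 bond is cut. This removes ring C and turns C2 into a secondary benzylic carbinol of opposite configuration, so the problem becomes an open-chain syn aldol. The forward step must be a clean SN2 closure with inversion, and 12 must have exactly one free phenol, the one that becomes O1.

12 ⇐ 11. One O–Si bond is cut, at the ring A oxygen next to C8–H. The reason is regiocontrol of the ring closure. The demand is that this silyl ether be the most labile of three, which is designed into 11: it is the only tert-butyldimethylsilyl ether with an unsubstituted neighbour, the other is wedged between the quaternary carbon and the acyl group, and O7 carries triisopropylsilyl.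

11 ⇐ 8 + 9 + 10. The C2–C3 and C3–O bonds are cut. This is the strategic cut: it divides the molecule into ring A with C4 and C3 (8), the oxygen on C3 (9) and ring B with C2 (10), and it creates both stereocentres at once. The forward step must trap a transient oxonium ylide with an aldehyde faster than the proton shift, under catalyst control of both faces.

8 ⇐ 6 (through 7). The C3=N2 bond is cut, leading back to a methyl ketone. The demand is diazo transfer to a methyl group on a very crowded aryl ketone without disturbing the ortho silyl ethers.

6 ⇐ 5. The O7–Si bond is cut; the forward step caps the phenol freed by the rearrangement with the bulkiest of the three silyl groups.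

5 ⇐ 4. The C6–C(quaternary) bond is cut and the allyl unit is returned to O7 as a prenyl ether ([3,3] retron). In 4 the two ortho positions are equivalent and the para position carries the acetyl group, so only one aromatic product is possible. An ether on a carbonyl-flanked oxygen was rejected: its para position (the future C8) is free, so the allyl group would move on by a Cope shift and arrive as a normal prenyl group on the wrong carbon. The demand is a thermal step that does not let the new phenol add to the new alkene.

4 ⇐ 3 ⇐ 1 + 2. Two O–Si bonds and then the O7–CH2 bond are cut. Alkylation precedes silylation because the hydroxyl para to the acetyl group of 1 is the most acidic and the least encumbered. The demand is mono-O-alkylation without C-alkylation of the electron-rich ring.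

## Other disconnections considered

Alternative 1: The cut is C3–C4. The forward step treats the dialdehyde A2, a ring A aldehyde whose ortho oxygen already carries the ring B-bearing oxoethyl unit and which is racemic at the future C2, with a chiral triazolium-derived carbene. The acyl anion equivalent formed at the ring A aldehyde adds to the aliphatic aldehyde, closes ring C and gives A1, while the labile C2 centre of A2 equilibrates (dynamic kinetic resolution).
- In its favour: ring closure and both stereocentres come from one organocatalytic step. The 3-hydroxyl emerges free, so no ether has to be removed at C3. The oxygen that becomes O1 is fixed before the key step. On these three points it is the better plan.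
- Against it here: the carbene should add faster to the unhindered aliphatic aldehyde than to the electron-rich, doubly ortho-substituted ring A aldehyde, which reverses the polarity pattern required. That aliphatic aldehyde also carries an α-aryloxy leaving group, so the carbene adduct can expel the ring A phenoxide and destroy the tether. The product keeps an acidic C3–H next to the ketone under the basic conditions of its own formation. Three methoxymethyl ethers must finally be removed with acid beside the alkene and its flanking phenols.
- Comparison: both plans create the two stereocentres from achiral or racemic material under one chiral catalyst. The chosen plan separates C–C formation from ring closure and pays with a Mitsunobu step and an extra deprotection. Alternative 1 is probably one or two steps shorter, but it depends on a chemoselectivity that the electronics of A2 oppose.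

Alternative 2: The cut runs through ring A (C5–C6, C7–C8, C4a–C5). The forward step irradiates the pyranone diazo ketone A4 in the presence of the siloxyalkyne A5. Wolff rearrangement gives a vinylketene, [2+2] addition of A5 gives a vinylcyclobutenone, and four-electron opening followed by six-electron closure and tautomerisation gives A3.
- In its favour: the substitution pattern of ring A is programmed by the polarity of the alkyne. The quaternary carbon lands between the two oxygens without a Claisen step, 5-OH and 7-O are differentiated automatically, and O1 is in ring C from the start, so the ortho-oxygen question never arises. The endgame is a single fluoride treatment. On regiochemistry and endgame it is the better plan.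
- Against it here: C2 and C3 are not made by the key step. They must be built enantioselectively into A4 and then survive ultraviolet light and heat as part of a β-alkoxy enone, which is itself photoactive and can open at C2–O1. The alkyne carbon that must bond to the ketene is neopentyl-like. The terminal alkene of A5 is a second partner for ketene or enone cycloaddition. Both A4 and A5 need multistep preparation.
- Comparison: the cascade is pericyclic with no catalyst control of configuration, whereas the chosen plan sets both centres by catalyst. In step count Alternative 2 is clearly longer.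

Alternative 3: The cut is C2–C3 as a ring-closing bond. The forward step decomposes the diazomethyl ketone A7 with the appropriate enantiomer of Rh2(PTTL)4; the carbene at C3 inserts into the benzylic C–H bond of the ortho ether and gives the flavanone A6.
- In its favour: ring C and the C2 centre form in one catalytic step with no activation or inversion of an alcohol. The ether fixes which oxygen becomes O1. The route to A7 uses the same rearrangement and diazo-transfer chemistry as the chosen plan, so the two are equal up to that point.
- Against it here: the ether oxygen sits where a five-membered oxonium ylide forms easily, and a Stevens-type 1,2-shift of the benzyl group is then the expected fate of such a carbene. Six-ring C–H insertion has to outrun this. Enantiocontrol with acceptor-only carbenes from diazomethyl ketones is usually modest. The C3 oxygen is not introduced at all. It needs a later enolate hydroxylation trans to the aryl group, which exposes a 5-oxygenated flavanone to base that can open it to the chalcone and erase C2. Acidic removal of the methoxymethyl groups follows.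
- Comparison: both plans use a rhodium carbene at C3. The chosen plan lets the carbene take the C3 oxygen and C2 in the same event; Alternative 3 forms only the C–C bond. In step count Alternative 3 is equal at best and more likely one step longer.

Key step: step 6

Assumption: the enantiomer of the phosphoric acid TRIP, that is 3,3′-bis(2,4,6-triisopropylphenyl)-1,1′-binaphthyl-2,2′-diyl hydrogen phosphate, is taken to be the one that delivers the (2R,3S) adduct 11.

## Route

Step 1
Reactants: 1 2,4,6-trihydroxyacetophenone; 2 3-methylbut-2-en-1-ol
Product: 3 1-[2,6-dihydroxy-4-(3-methylbut-2-en-1-yloxy)phenyl]ethanone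
Conditions: PPh3, DIAD, THF, 0 °C → rt (1 dried azeotropically, 2 as limiting reagent)
Reagents that add atoms: none
Why: Mitsunobu etherification; the hydroxyl para to the acetyl group is the most acidic and the only one neither hydrogen-bonded to nor crowded by the carbonyl, so it should be alkylated selectively, and the neutral conditions avoid the C-prenylation that phenoxide alkylation of this ring suffers.

Step 2
Reactants: 3 1-[2,6-dihydroxy-4-(3-methylbut-2-en-1-yloxy)phenyl]ethanone
Product: 4 1-[2,6-bis(tert-butyldimethylsilyloxy)-4-(3-methylbut-2-en-1-yloxy)phenyl]ethanone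
Conditions: TBSCl (3 equiv), imidazole, DMAP (cat.), DMF, 40 °C
Reagents that add atoms: tert-butyldimethylsilyl chloride, CC(C)(C)[Si](C)(C)Cl
Why: Silylation of both carbonyl-flanked phenols; two identical groups keep the ring symmetric, so the coming rearrangement has a single possible outcome.

Step 3
Reactants: 4 1-[2,6-bis(tert-butyldimethylsilyloxy)-4-(3-methylbut-2-en-1-yloxy)phenyl]ethanone
Product: 5 1-[2,6-bis(tert-butyldimethylsilyloxy)-4-hydroxy-3-(2-methylbut-3-en-2-yl)phenyl]ethanone
Conditions: PhNEt2, 190 °C, sealed tube, Ar
Reagents that add atoms: none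
Why: Aromatic Claisen rearrangement; the two ortho positions are equivalent and the para position carries the acetyl group, so only the ortho product with the inverted (1,1-dimethylallyl) unit can aromatise. The amine solvent speeds tautomerisation of the dienone and suppresses acid-catalysed addition of the new phenol to the new alkene.

Step 4
Reactants: 5 1-[2,6-bis(tert-butyldimethylsilyloxy)-4-hydroxy-3-(2-methylbut-3-en-2-yl)phenyl]ethanone
Product: 6 1-[2,6-bis(tert-butyldimethylsilyloxy)-3-(2-methylbut-3-en-2-yl)-4-(triisopropylsilyloxy)phenyl]ethanone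
Conditions: TIPSOTf, 2,6-lutidine, CH2Cl2, 0 °C → rt
Reagents that add atoms: triisopropylsilyl trifluoromethanesulfonate, CC(C)[Si](OS(=O)(=O)C(F)(F)F)(C(C)C)C(C)C
Why: Silylation of a phenol beside a quaternary carbon needs the silyl triflate; the bulkier group on this oxygen is what later allows one tert-butyldimethylsilyl ether to be removed alone.

Step 5
Reactants: 6 1-[2,6-bis(tert-butyldimethylsilyloxy)-3-(2-methylbut-3-en-2-yl)-4-(triisopropylsilyloxy)phenyl]ethanone
Product: 8 2-diazo-1-[2,6-bis(tert-butyldimethylsilyloxy)-3-(2-methylbut-3-en-2-yl)-4-(triisopropylsilyloxy)phenyl]ethanone, via trifluoroacetyl diketone 7 (not isolated)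
Conditions: LiN(SiMe3)2, THF, −78 °C; CF3CO2CH2CF3, −78 °C; aqueous HCl quench, crude 7 taken on; 4-AcNHC6H4SO2N3, Et3N, H2O, MeCN, rt
Reagents that add atoms: 4-acetamidobenzenesulfonyl azide, CC(=O)Nc1ccc(cc1)S(=O)(=O)N=[N+]=[N-]; 2,2,2-trifluoroethyl trifluoroacetate, O=C(OCC(F)(F)F)C(F)(F)F (trifluoroacetyl group of 7 only)
Why: Detrifluoroacetylative diazo transfer; Claisen condensation of the lithium enolate with the trifluoroacetate activates the methyl group as a 1,3-diketone, and the sulfonyl azide then transfers the diazo group while the trifluoroacetyl group leaves as the N-acylsulfonamide. The enolate is kept at −78 °C so that no silyl group moves from an ortho oxygen to the enolate oxygen.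

Step 6
Reactants: 8 2-diazo-1-[2,6-bis(tert-butyldimethylsilyloxy)-3-(2-methylbut-3-en-2-yl)-4-(triisopropylsilyloxy)phenyl]ethanone; 9 4-methoxybenzyl alcohol; 10 4-acetoxybenzaldehyde
Product: 11 (2R,3S)-3-(4-acetoxyphenyl)-1-[2,6-bis(tert-butyldimethylsilyloxy)-3-(2-methylbut-3-en-2-yl)-4-(triisopropylsilyloxy)phenyl]-3-hydroxy-2-(4-methoxybenzyloxy)propan-1-one (syn)
Conditions: Rh2(OAc)4 (2 mol %), TRIP (5 mol %, enantiomer chosen for (2R,3S)-11), 4 Å MS, CH2Cl2, −20 °C, 8 and 9 added over 2 h to 10 and the catalysts
Reagents that add atoms: none
Why: Rh2(OAc)4 extrudes N2 from 8 to give an electrophilic acyl carbene at the future C3; 9 adds through oxygen to give a protic oxonium ylide, in effect a metal-associated enol, and before the 1,2-proton shift can complete a plain O–H insertion this enol adds to 10, which the phosphoric acid activates by hydrogen bonding. The closest known reaction type is the three-component aldol-type trapping of oxonium ylides from diazo carbonyl compounds, alcohols and aldehydes under Rh2(OAc)4 and chiral phosphoric acid co-catalysis. No ring is closed; the C3–O and C2–C3 bonds are formed. Both stereocentres arise in the C–C bond-forming event: the acid bridges the enol O–H and the aldehyde oxygen in a cyclic hydrogen-bonded transition state, which fixes the enol face (chain C2, R; target C3) and the aldehyde face (chain C3, S; target C2 before inversion) and places the two oxygens syn. The step needs intermolecular ylide formation and trapping to win over every intramolecular path and over the proton shift. The two ortho silyloxy groups twist the acyl group out of the ring plane, so neither their weakly basic oxygens nor the distant vinyl group can reach the carbene; the acetoxy group keeps 10 electrophilic; and slow addition of 8 holds the carbene concentration low. The main by-product expected is the simple O–H insertion ether.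

Step 7
Reactants: 11 (2R,3S)-3-(4-acetoxyphenyl)-1-[2,6-bis(tert-butyldimethylsilyloxy)-3-(2-methylbut-3-en-2-yl)-4-(triisopropylsilyloxy)phenyl]-3-hydroxy-2-(4-methoxybenzyloxy)propan-1-one
Product: 12 (2R,3S)-3-(4-acetoxyphenyl)-1-[2-(tert-butyldimethylsilyloxy)-6-hydroxy-3-(2-methylbut-3-en-2-yl)-4-(triisopropylsilyloxy)phenyl]-3-hydroxy-2-(4-methoxybenzyloxy)propan-1-one
Conditions: Bu4NF (1.05 equiv), AcOH (1.2 equiv), THF, −20 → 0 °C
Reagents that add atoms: none
Why: Fluoride cleavage of an aryl silyl ether; of the three only the one next to C8–H is a tert-butyldimethylsilyl ether with an open flank, the other is shielded by the quaternary carbon and the acyl group, and the third is triisopropylsilyl. Buffering with acetic acid should prevent retro-aldol cleavage, epimerisation at the α-carbon and loss of the aryl acetate.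

Step 8
Reactants: 12 (2R,3S)-3-(4-acetoxyphenyl)-1-[2-(tert-butyldimethylsilyloxy)-6-hydroxy-3-(2-methylbut-3-en-2-yl)-4-(triisopropylsilyloxy)phenyl]-3-hydroxy-2-(4-methoxybenzyloxy)propan-1-one
Product: 13 (2R,3R)-2-(4-acetoxyphenyl)-5-(tert-butyldimethylsilyloxy)-3-(4-methoxybenzyloxy)-6-(2-methylbut-3-en-2-yl)-7-(triisopropylsilyloxy)chroman-4-one
Conditions: PPh3, DIAD, THF (0.01 M), 0 °C → rt
Reagents that add atoms: none
Why: Intramolecular Mitsunobu etherification (6-exo-tet SN2): the only free phenol displaces the activated benzylic oxygen with inversion, turning C2 from S to R and giving the trans ring with C3 untouched. The 4-acetoxy group disfavours ionisation of the benzylic centre, and because the other ortho oxygen is still silylated the ring can close only to the 6-substituted isomer.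

Step 9
Reactants: 13 (2R,3R)-2-(4-acetoxyphenyl)-5-(tert-butyldimethylsilyloxy)-3-(4-methoxybenzyloxy)-6-(2-methylbut-3-en-2-yl)-7-(triisopropylsilyloxy)chroman-4-one
Product: 14 (2R,3R)-2-(4-acetoxyphenyl)-5-(tert-butyldimethylsilyloxy)-3-hydroxy-6-(2-methylbut-3-en-2-yl)-7-(triisopropylsilyloxy)chroman-4-one
Conditions: DDQ, CH2Cl2/pH 7 phosphate buffer (10:1), 0 °C → rt
Reagents that add atoms: none
Why: Oxidative cleavage of the 4-methoxybenzyl ether by hydride abstraction and hydrolysis of the resulting oxocarbenium ion. C2–H is benzylic only to an electron-poor acetoxyphenyl ring, the allyl group has no allylic hydrogen, and all phenols are masked, so the quinone should react only at the ether.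

Step 10
Reactants: 14 (2R,3R)-2-(4-acetoxyphenyl)-5-(tert-butyldimethylsilyloxy)-3-hydroxy-6-(2-methylbut-3-en-2-yl)-7-(triisopropylsilyloxy)chroman-4-one
Product: 16 (2R,3R)-3,5,7-trihydroxy-2-(4-hydroxyphenyl)-6-(2-methylbut-3-en-2-yl)chroman-4-one, via phenolic acetate 15 (not isolated)
Conditions: Bu4NF (2.5 equiv), AcOH (3 equiv), THF, 0 °C → rt; then NH4OAc, MeOH/H2O (4:1), rt
Reagents that add atoms: none
Why: Buffered fluoride removes both aryl silyl ethers, and ammonium acetate-mediated methanolysis then removes the aryl acetate in the same flask. Both stages are near neutral, which avoids base-induced opening of ring C, epimerisation at C2 or C3 and oxidation to the flavonol.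

## Compound list

1 | 2,4,6-trihydroxyacetophenone | CC(=O)c1c(O)cc(O)cc1O | starting material
2 | 3-methylbut-2-en-1-ol | CC(C)=CCO | starting material
3 | 1-[2,6-dihydroxy-4-(3-methylbut-2-en-1-yloxy)phenyl]ethanone | CC(=O)c1c(O)cc(OCC=C(C)C)cc1O | intermediate
4 | 1-[2,6-bis(tert-butyldimethylsilyloxy)-4-(3-methylbut-2-en-1-yloxy)phenyl]ethanone | CC(=O)c1c(O[Si](C)(C)C(C)(C)C)cc(OCC=C(C)C)cc1O[Si](C)(C)C(C)(C)C | intermediate
5 | 1-[2,6-bis(tert-butyldimethylsilyloxy)-4-hydroxy-3-(2-methylbut-3-en-2-yl)phenyl]ethanone | CC(=O)c1c(O[Si](C)(C)C(C)(C)C)cc(O)c(C(C)(C)C=C)c1O[Si](C)(C)C(C)(C)C | intermediate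
6 | 1-[2,6-bis(tert-butyldimethylsilyloxy)-3-(2-methylbut-3-en-2-yl)-4-(triisopropylsilyloxy)phenyl]ethanone | CC(=O)c1c(O[Si](C)(C)C(C)(C)C)cc(O[Si](C(C)C)(C(C)C)C(C)C)c(C(C)(C)C=C)c1O[Si](C)(C)C(C)(C)C | intermediate
7 | 1-[2,6-bis(tert-butyldimethylsilyloxy)-3-(2-methylbut-3-en-2-yl)-4-(triisopropylsilyloxy)phenyl]-4,4,4-trifluorobutane-1,3-dione | O=C(CC(=O)C(F)(F)F)c1c(O[Si](C)(C)C(C)(C)C)cc(O[Si](C(C)C)(C(C)C)C(C)C)c(C(C)(C)C=C)c1O[Si](C)(C)C(C)(C)C | intermediate (not isolated)
8 | 2-diazo-1-[2,6-bis(tert-butyldimethylsilyloxy)-3-(2-methylbut-3-en-2-yl)-4-(triisopropylsilyloxy)phenyl]ethanone | [N-]=[N+]=CC(=O)c1c(O[Si](C)(C)C(C)(C)C)cc(O[Si](C(C)C)(C(C)C)C(C)C)c(C(C)(C)C=C)c1O[Si](C)(C)C(C)(C)C | intermediate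
9 | 4-methoxybenzyl alcohol | COc1ccc(CO)cc1 | starting material
10 | 4-acetoxybenzaldehyde | CC(=O)Oc1ccc(C=O)cc1 | starting material
11 | (2R,3S)-3-(4-acetoxyphenyl)-1-[2,6-bis(tert-butyldimethylsilyloxy)-3-(2-methylbut-3-en-2-yl)-4-(triisopropylsilyloxy)phenyl]-3-hydroxy-2-(4-methoxybenzyloxy)propan-1-one | C=CC(C)(C)c1c(O[Si](C(C)C)(C(C)C)C(C)C)cc(O[Si](C)(C)C(C)(C)C)c(c1O[Si](C)(C)C(C)(C)C)C(=O)[C@H](OCc1ccc(OC)cc1)[C@H](c1ccc(OC(C)=O)cc1)O | intermediate
12 | (2R,3S)-3-(4-acetoxyphenyl)-1-[2-(tert-butyldimethylsilyloxy)-6-hydroxy-3-(2-methylbut-3-en-2-yl)-4-(triisopropylsilyloxy)phenyl]-3-hydroxy-2-(4-methoxybenzyloxy)propan-1-one | C=CC(C)(C)c1c(O[Si](C(C)C)(C(C)C)C(C)C)cc(O)c(c1O[Si](C)(C)C(C)(C)C)C(=O)[C@H](OCc1ccc(OC)cc1)[C@H](c1ccc(OC(C)=O)cc1)O | intermediate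
13 | (2R,3R)-2-(4-acetoxyphenyl)-5-(tert-butyldimethylsilyloxy)-3-(4-methoxybenzyloxy)-6-(2-methylbut-3-en-2-yl)-7-(triisopropylsilyloxy)chroman-4-one | C=CC(C)(C)c1c(O[Si](C(C)C)(C(C)C)C(C)C)cc2c(c1O[Si](C)(C)C(C)(C)C)C(=O)[C@H](OCc1ccc(OC)cc1)[C@@H](c1ccc(OC(C)=O)cc1)O2 | intermediate
14 | (2R,3R)-2-(4-acetoxyphenyl)-5-(tert-butyldimethylsilyloxy)-3-hydroxy-6-(2-methylbut-3-en-2-yl)-7-(triisopropylsilyloxy)chroman-4-one | C=CC(C)(C)c1c(O[Si](C(C)C)(C(C)C)C(C)C)cc2c(c1O[Si](C)(C)C(C)(C)C)C(=O)[C@H](O)[C@@H](c1ccc(OC(C)=O)cc1)O2 | intermediate
15 | (2R,3R)-2-(4-acetoxyphenyl)-3,5,7-trihydroxy-6-(2-methylbut-3-en-2-yl)chroman-4-one | C=CC(C)(C)c1c(O)cc2c(c1O)C(=O)[C@H](O)[C@@H](c1ccc(OC(C)=O)cc1)O2 | intermediate (not isolated)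
16 | (2R,3R)-3,5,7-trihydroxy-2-(4-hydroxyphenyl)-6-(2-methylbut-3-en-2-yl)chroman-4-one | C=CC(C)(C)c1c(O)cc2c(c1O)C(=O)[C@H](O)[C@@H](c1ccc(O)cc1)O2 | target

## Step count and least certain steps

Total: 10 steps. Longest linear sequence: 10 steps (1 → 16); 2, 9 and 10 are bought and enter at steps 1 and 6.

Step 6 (key step). The proton shift of the oxonium ylide may outrun the aldol trapping, because the enol sits on a very crowded aryl ketone and the aldehyde is only moderately activated; facial control by the acid may also be incomplete for so hindered an enol. Fallback: setting out from 8 and 9, Rh2(OAc)4 alone should give the plain O–H insertion product, the α-(4-methoxybenzyloxy) ketone F1. Its Z-boron enolate, formed with the matched enantiomer of Ipc2BOTf and iPr2NEt, should add to 10 through a closed chair-like transition state to give the syn adduct, returning to the route at 11.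

Step 3. At the temperature needed, the newly formed phenol may react further with the neighbouring vinyl group (ene-type isomerisation of the allyl unit or cyclisation to a dihydrobenzofuran). Fallback: setting out from 4, the rearrangement is run in PhNEt2 with N,O-bis(trimethylsilyl)acetamide so that the phenol is captured as it forms, giving the trimethylsilyl ether F2; mild methanolysis returns to the route at 5.

Step 5. Silyl transfer from an ortho oxygen to the enolate oxygen, or incomplete acylation of the crowded enolate, may erode the diazo transfer. Fallback: setting out from 6, condensation with N,N-dimethylformamide dimethyl acetal (no strong base) should give the enaminone F3, and its cycloaddition with the sulfonyl azide followed by cycloreversion should deliver the diazo ketone, returning at 8.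

Step 7. Discrimination among the three silyl ethers is steric only, so over-desilylation or attack at the wrong ether may occur. Fallback: setting out from 11, excess Bu4NF/AcOH removes all three silyl groups to give the triol F4. Mitsunobu closure then relies on the less hindered ortho hydroxyl, the other being chelated and buttressed by the quaternary carbon, and gives the 5,7-dihydroxy flavanone ether F5. DDQ removes the 4-methoxybenzyl group and the route is rejoined at 15, which is deacetylated as in the second stage of step 10.

Step 8. Dehydration of the activated β-hydroxy ketone toward the enone, or sluggish attack by the chelated phenol, may compete with substitution and erode C2. Fallback: setting out from 12, NH4OAc in aqueous MeOH removes the ring B acetate to give the 4-hydroxybenzylic alcohol F6. A catalytic sulfonic acid then closes ring C through the para-quinone methide. Since this closure is reversible and C3 is intact, the more stable trans isomer F7 should accumulate. Acetylation of the single free phenol (Ac2O, pyridine) returns to the route at 13.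

## Further compounds

F1 | step 6 | 1-[2,6-bis(tert-butyldimethylsilyloxy)-3-(2-methylbut-3-en-2-yl)-4-(triisopropylsilyloxy)phenyl]-2-(4-methoxybenzyloxy)ethanone | COc1ccc(COCC(=O)c2c(O[Si](C)(C)C(C)(C)C)cc(O[Si](C(C)C)(C(C)C)C(C)C)c(C(C)(C)C=C)c2O[Si](C)(C)C(C)(C)C)cc1
F2 | step 3 | 1-[2,6-bis(tert-butyldimethylsilyloxy)-3-(2-methylbut-3-en-2-yl)-4-(trimethylsilyloxy)phenyl]ethanone | CC(=O)c1c(O[Si](C)(C)C(C)(C)C)cc(O[Si](C)(C)C)c(C(C)(C)C=C)c1O[Si](C)(C)C(C)(C)C
F3 | step 5 | (E)-1-[2,6-bis(tert-butyldimethylsilyloxy)-3-(2-methylbut-3-en-2-yl)-4-(triisopropylsilyloxy)phenyl]-3-(dimethylamino)prop-2-en-1-one | CN(C)/C=C/C(=O)c1c(O[Si](C)(C)C(C)(C)C)cc(O[Si](C(C)C)(C(C)C)C(C)C)c(C(C)(C)C=C)c1O[Si](C)(C)C(C)(C)C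
F4 | step 7 | (2R,3S)-3-(4-acetoxyphenyl)-3-hydroxy-2-(4-methoxybenzyloxy)-1-[2,4,6-trihydroxy-3-(2-methylbut-3-en-2-yl)phenyl]propan-1-one | C=CC(C)(C)c1c(O)cc(O)c(c1O)C(=O)[C@H](OCc1ccc(OC)cc1)[C@H](c1ccc(OC(C)=O)cc1)O
F5 | step 7 | (2R,3R)-2-(4-acetoxyphenyl)-5,7-dihydroxy-3-(4-methoxybenzyloxy)-6-(2-methylbut-3-en-2-yl)chroman-4-one | C=CC(C)(C)c1c(O)cc2c(c1O)C(=O)[C@H](OCc1ccc(OC)cc1)[C@@H](c1ccc(OC(C)=O)cc1)O2
F6 | step 8 | (2R,3S)-1-[2-(tert-butyldimethylsilyloxy)-6-hydroxy-3-(2-methylbut-3-en-2-yl)-4-(triisopropylsilyloxy)phenyl]-3-hydroxy-3-(4-hydroxyphenyl)-2-(4-methoxybenzyloxy)propan-1-one | C=CC(C)(C)c1c(O[Si](C(C)C)(C(C)C)C(C)C)cc(O)c(c1O[Si](C)(C)C(C)(C)C)C(=O)[C@H](OCc1ccc(OC)cc1)[C@H](c1ccc(O)cc1)O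
F7 | step 8 | (2R,3R)-5-(tert-butyldimethylsilyloxy)-2-(4-hydroxyphenyl)-3-(4-methoxybenzyloxy)-6-(2-methylbut-3-en-2-yl)-7-(triisopropylsilyloxy)chroman-4-one | C=CC(C)(C)c1c(O[Si](C(C)C)(C(C)C)C(C)C)cc2c(c1O[Si](C)(C)C(C)(C)C)C(=O)[C@H](OCc1ccc(OC)cc1)[C@@H](c1ccc(O)cc1)O2
A1 | alternative 1 | (2R,3R)-3-hydroxy-5,7-bis(methoxymethoxy)-2-[4-(methoxymethoxy)phenyl]-6-(2-methylbut-3-en-2-yl)chroman-4-one | C=CC(C)(C)c1c(OCOC)cc2c(c1OCOC)C(=O)[C@H](O)[C@@H](c1ccc(OCOC)cc1)O2
A2 | alternative 1 | 2-[2-formyl-3,5-bis(methoxymethoxy)-4-(2-methylbut-3-en-2-yl)phenoxy]-2-[4-(methoxymethoxy)phenyl]acetaldehyde (racemic) | C=CC(C)(C)c1c(OCOC)cc(OC(C=O)c2ccc(OCOC)cc2)c(C=O)c1OCOC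
A3 | alternative 2 | (2R,3R)-3-(tert-butyldimethylsilyloxy)-2-[4-(tert-butyldimethylsilyloxy)phenyl]-5-hydroxy-6-(2-methylbut-3-en-2-yl)-7-(triisopropylsilyloxy)chroman-4-one | C=CC(C)(C)c1c(O[Si](C(C)C)(C(C)C)C(C)C)cc2c(c1O)C(=O)[C@H](O[Si](C)(C)C(C)(C)C)[C@@H](c1ccc(O[Si](C)(C)C(C)(C)C)cc1)O2
A4 | alternative 2 | (2R,3R)-3-(tert-butyldimethylsilyloxy)-2-[4-(tert-butyldimethylsilyloxy)phenyl]-6-(2-diazoacetyl)-2,3-dihydro-4H-pyran-4-one | [N-]=[N+]=CC(=O)C1=CC(=O)[C@H](O[Si](C)(C)C(C)(C)C)[C@@H](c2ccc(O[Si](C)(C)C(C)(C)C)cc2)O1
A5 | alternative 2 | [(3,3-dimethylpent-4-en-1-yn-1-yl)oxy]triisopropylsilane | C=CC(C)(C)C#CO[Si](C(C)C)(C(C)C)C(C)C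
A6 | alternative 3 | (2S)-5-(tert-butyldimethylsilyloxy)-7-(methoxymethoxy)-2-[4-(methoxymethoxy)phenyl]-6-(2-methylbut-3-en-2-yl)chroman-4-one | C=CC(C)(C)c1c(OCOC)cc2c(c1O[Si](C)(C)C(C)(C)C)C(=O)C[C@@H](c1ccc(OCOC)cc1)O2
A7 | alternative 3 | 2-diazo-1-[2-(tert-butyldimethylsilyloxy)-4-(methoxymethoxy)-6-{[4-(methoxymethoxy)phenyl]methoxy}-3-(2-methylbut-3-en-2-yl)phenyl]ethanone | [N-]=[N+]=CC(=O)c1c(OCc2ccc(OCOC)cc2)cc(OCOC)c(C(C)(C)C=C)c1O[Si](C)(C)C(C)(C)C
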